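## Retrosynthetic overview
1. 18 ⇒ 17. One global hydrogenation turns the ArC≡C unit into the CH2CH2 bridge and frees three phenols. All O-protection is benzyl, and the OMe is bought in place.
2. Key idea: ring B is never substituted as an arene (no Friedel–Crafts p-hydroxybenzylation, no Wittig or cross-coupling on a crowded arene). Phenol 17 ⇒ its non-aromatic tautomer, the 4-arylidene-3-alkynylcyclohex-2-enone 16, which aromatises without an oxidant (isoaromatisation).
3. 16 ⇒ lithium acetylide 14 + 6-arylidene vinylogous ester 9 (Stork–Danheiser 1,2-addition and carbonyl transposition), telescoped with line 2.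
4. 9 ⇒ cyclohexane-1,3-dione 1 + 2 × aldehyde 2 (C-2 by reductive alkylation, C-6 by α'-aldol condensation), so enolate regiochemistry sets the 1,2,3,4-pattern. 13 ⇒ aldehyde 10 (benzylation, Ohira–Bestmann).
5. Ring order: no ring is closed. Rings A, C and D are bought as arenes. Ring B is bought as the carbocycle of 1 and becomes aromatic in step 6.

Assumption: the target SMILES has no stereocentre and no stereogenic axis, so the compound is achiral and there is no enantiomer to select. The transient stereocentres in 7, 8 and 15 and the C=C geometry in 9, 15 and 16 are all erased in step 6.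

## Route

Step 1
Reactants: 1 cyclohexane-1,3-dione; 2 4-(benzyloxy)benzaldehyde
Product: 4 2-[4-(benzyloxy)benzyl]cyclohexane-1,3-dione, via 2-[4-(benzyloxy)benzylidene]cyclohexane-1,3-dione 3 (not isolated)
Conditions: Hantzsch ester (1.05 equiv), L-proline (20 mol %), CH2Cl2, rt
Reagents that add atoms: none
Why: Organocatalytic three-component reductive alkylation, in which a proline-catalysed Knoevenagel condensation gives alkylidene 3 and the Hantzsch ester reduces it by conjugate hydride transfer faster than a second dione can add, so C-2 is cleanly mono-benzylated and no stereocentre forms.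

Step 2
Reactants: 4 2-[4-(benzyloxy)benzyl]cyclohexane-1,3-dione
Product: 5 3-(benzyloxy)-2-[4-(benzyloxy)benzyl]cyclohex-2-en-1-one
Conditions: BnOH (2 equiv), TsOH·H2O (5 mol %), PhMe, reflux, Dean–Stark
Reagents that add atoms: benzyl alcohol, OCc1ccccc1
Why: Acid-catalysed enol etherification (vinylogous Fischer esterification) driven by azeotropic water removal gives a single vinylogous ester because the two carbonyls of 4 are equivalent, and benzyl is chosen as the O-alkyl group so that every O-protecting group falls in step 7 even if some material in step 6 aromatises with this ether still in place.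

Step 3
Reactants: 5 3-(benzyloxy)-2-[4-(benzyloxy)benzyl]cyclohex-2-en-1-one; 2 4-(benzyloxy)benzaldehyde
Product: 9 (6E)-3-(benzyloxy)-2-[4-(benzyloxy)benzyl]-6-[4-(benzyloxy)benzylidene]cyclohex-2-en-1-one, via lithium α'-enolate of 5 6 (not isolated), via lithium aldolate 7 (not isolated), via aldol mesylate 8 (not isolated)
Conditions: LDA (1.1 equiv), THF, −78 °C; 2; MsCl (1.5 equiv), −78 → 0 °C; DBU (3 equiv), rt
Reagents that add atoms: lithium diisopropylamide, [Li]N(C(C)C)C(C)C (Li, in 6 and 7 only); methanesulfonyl chloride, CS(=O)(=O)Cl (mesyl group, in 8 only)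
Why: Directed aldol condensation on a Stork–Danheiser α'-enolate, in which LDA deprotonates the vinylogous ester kinetically at C-6 (C-2 is blocked and γ-deprotonation is slower), the aldolate is trapped as its mesylate before it can revert, and DBU-induced E1cB elimination gives the conjugated E-arylidene.

Step 4
Reactants: 10 3-hydroxy-5-methoxybenzaldehyde
Product: 11 3-(benzyloxy)-5-methoxybenzaldehyde
Conditions: BnBr (1.1 equiv), K2CO3, DMF, rt
Reagents that add atoms: benzyl bromide, BrCc1ccccc1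
Why: Williamson ether synthesis (SN2 of the phenoxide on benzyl bromide), which leaves the aldehyde and the methyl ether untouched.

Step 5
Reactants: 11 3-(benzyloxy)-5-methoxybenzaldehyde
Product: 13 1-(benzyloxy)-3-ethynyl-5-methoxybenzene, via 1-(benzyloxy)-3-(2-diazoethenyl)-5-methoxybenzene 12 (not isolated)
Conditions: Ohira–Bestmann reagent (1.2 equiv), K2CO3 (2 equiv), MeOH, 0 °C → rt
Reagents that add atoms: dimethyl (1-diazo-2-oxopropyl)phosphonate, COP(=O)(OC)C(=[N+]=[N-])C(C)=O
Why: Ohira–Bestmann variant of the Seyferth–Gilbert homologation, in which methanolysis unmasks the diazomethylphosphonate anion, HWE-type olefination gives diazoalkene 12, and N2 loss with a 1,2-H shift gives the terminal alkyne from this non-enolisable aldehyde.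

Step 6 (key step)
Reactants: 9 (6E)-3-(benzyloxy)-2-[4-(benzyloxy)benzyl]-6-[4-(benzyloxy)benzylidene]cyclohex-2-en-1-one; 13 1-(benzyloxy)-3-ethynyl-5-methoxybenzene
Product: 17 2,4-bis[4-(benzyloxy)benzyl]-3-{[3-(benzyloxy)-5-methoxyphenyl]ethynyl}phenol, via lithium acetylide of 13 14 (not isolated), via tertiary propargylic carbinol 15 (not isolated), via (4E)-4-arylidene-3-alkynylcyclohex-2-enone 16 (not isolated)
Conditions: 13 (1.3 equiv), n-BuLi (1.25 equiv), THF, −78 °C; 9, −78 → 0 °C; 1 M HCl, 0 °C → rt; phase cut, then TsOH·H2O (10 mol %), PhMe, 60–80 °C (telescoped)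
Reagents that add atoms: n-butyllithium, [Li]CCCC (Li, in 14 only); water, O (supplies the new carbonyl and phenol oxygen, while the carbinol OH leaves as water)
Why: Proposed new method: a Stork–Danheiser 1,2-addition and acid-induced carbonyl transposition (a slim, weakly basic acetylide on a ketone with no α-hydrogen) gives 16, a non-aromatic keto tautomer of 17, so acid-catalysed enolisation towards C-6, protonation of the exocyclic carbon and loss of H-5 move the exocyclic C=C into the ring irreversibly and without an oxidant, the closest known reaction types being the isoaromatisation of arylidenecyclohexenones to benzylphenols and the tautomerisation of 4-methylenecyclohex-2-enones to p-alkylphenols.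

Step 7
Reactants: 17 2,4-bis[4-(benzyloxy)benzyl]-3-{[3-(benzyloxy)-5-methoxyphenyl]ethynyl}phenol
Product: 18 2,4-bis(4-hydroxybenzyl)-3-[2-(3-hydroxy-5-methoxyphenyl)ethyl]phenol (target)
Conditions: H2 (4 bar), 10 % Pd/C, EtOAc/EtOH 1:1, rt
Reagents that add atoms: none
Why: Heterogeneous catalytic hydrogenation and hydrogenolysis, in which Pd/C saturates the diarylalkyne through the stilbene and cleaves the three aryl benzyl ethers in the same operation, while the aryl methyl ether, the diarylmethane C–C bonds and the phenols are inert and no stereocentre arises.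

## Compound list
1 | cyclohexane-1,3-dione | O=C1CCCC(=O)C1 | starting material
2 | 4-(benzyloxy)benzaldehyde | O=Cc1ccc(OCc2ccccc2)cc1 | starting material
3 | 2-[4-(benzyloxy)benzylidene]cyclohexane-1,3-dione | O=C1CCCC(=O)C1=Cc1ccc(OCc2ccccc2)cc1 | intermediate (not isolated)
4 | 2-[4-(benzyloxy)benzyl]cyclohexane-1,3-dione | O=C1CCCC(=O)C1Cc1ccc(OCc2ccccc2)cc1 | intermediate
5 | 3-(benzyloxy)-2-[4-(benzyloxy)benzyl]cyclohex-2-en-1-one | O=C1CCCC(OCc2ccccc2)=C1Cc1ccc(OCc2ccccc2)cc1 | intermediate
6 | lithium α'-enolate (cross-conjugated dienolate) of 5 | [Li]OC1=CCCC(OCc2ccccc2)=C1Cc1ccc(OCc2ccccc2)cc1 | intermediate (not isolated)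
7 | lithium aldolate of 6 and 2 (racemic diastereomer mixture) | [Li]OC(c1ccc(OCc2ccccc2)cc1)C1CCC(OCc2ccccc2)=C(Cc2ccc(OCc3ccccc3)cc2)C1=O | intermediate (not isolated)
8 | aldol mesylate (racemic diastereomer mixture) | CS(=O)(=O)OC(c1ccc(OCc2ccccc2)cc1)C1CCC(OCc2ccccc2)=C(Cc2ccc(OCc3ccccc3)cc2)C1=O | intermediate (not isolated)
9 | (6E)-3-(benzyloxy)-2-[4-(benzyloxy)benzyl]-6-[4-(benzyloxy)benzylidene]cyclohex-2-en-1-one | O=C1/C(=C/c2ccc(OCc3ccccc3)cc2)CCC(OCc2ccccc2)=C1Cc1ccc(OCc2ccccc2)cc1 | intermediate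
10 | 3-hydroxy-5-methoxybenzaldehyde | O=Cc1cc(O)cc(OC)c1 | starting material
11 | 3-(benzyloxy)-5-methoxybenzaldehyde | O=Cc1cc(OC)cc(OCc2ccccc2)c1 | intermediate
12 | 1-(benzyloxy)-3-(2-diazoethenyl)-5-methoxybenzene | [N-]=[N+]=C=Cc1cc(OC)cc(OCc2ccccc2)c1 | intermediate (not isolated)
13 | 1-(benzyloxy)-3-ethynyl-5-methoxybenzene | C#Cc1cc(OC)cc(OCc2ccccc2)c1 | intermediate
14 | lithium [3-(benzyloxy)-5-methoxyphenyl]acetylide | [Li]C#Cc1cc(OC)cc(OCc2ccccc2)c1 | intermediate (not isolated)
15 | (6E)-3-(benzyloxy)-2-[4-(benzyloxy)benzyl]-6-[4-(benzyloxy)benzylidene]-1-{[3-(benzyloxy)-5-methoxyphenyl]ethynyl}cyclohex-2-en-1-ol (racemic; formed first as its Li alkoxide) | OC1(C#Cc2cc(OC)cc(OCc3ccccc3)c2)/C(=C/c2ccc(OCc3ccccc3)cc2)CCC(OCc2ccccc2)=C1Cc1ccc(OCc2ccccc2)cc1 | intermediate (not isolated)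
16 | (4E)-2-[4-(benzyloxy)benzyl]-4-[4-(benzyloxy)benzylidene]-3-{[3-(benzyloxy)-5-methoxyphenyl]ethynyl}cyclohex-2-en-1-one | O=C1CC/C(=C\c2ccc(OCc3ccccc3)cc2)C(C#Cc2cc(OC)cc(OCc3ccccc3)c2)=C1Cc1ccc(OCc2ccccc2)cc1 | intermediate (not isolated)
17 | 2,4-bis[4-(benzyloxy)benzyl]-3-{[3-(benzyloxy)-5-methoxyphenyl]ethynyl}phenol | Oc1ccc(Cc2ccc(OCc3ccccc3)cc2)c(C#Cc2cc(OC)cc(OCc3ccccc3)c2)c1Cc1ccc(OCc2ccccc2)cc1 | intermediate
18 | 2,4-bis(4-hydroxybenzyl)-3-[2-(3-hydroxy-5-methoxyphenyl)ethyl]phenol (achiral) | COc1cc(O)cc(CCc2c(Cc3ccc(O)cc3)ccc(O)c2Cc2ccc(O)cc2)c1 | target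

## Step count
- Total step count: 7.
- Longest linear sequence: 5 (steps 1, 2, 3, 6, 7 from 1). Steps 4 and 5 form the two-step side branch.

## Three steps most likely to fail

**Step 6.** The acetylide may fail to add to the doubly deactivated, cross-conjugated ketone. Alternatively, 16 may undergo retro-vinylogous aldol cleavage or resist the exo-to-endo shift.

The fallback gives up the redox-neutral plan, sets out from 5 and comes back at 17.
- Compound 5 is deprotonated with LDA and alkylated with commercial 4-(benzyloxy)benzyl bromide to give racemic 3-(benzyloxy)-2,6-bis[4-(benzyloxy)benzyl]cyclohex-2-en-1-one F1.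
- Acetylide 14, with CeCl3 to suppress enolisation, adds to give the tertiary carbinol F2.
- 1 M HCl transposes F2 to 2,4-bis[4-(benzyloxy)benzyl]-3-{[3-(benzyloxy)-5-methoxyphenyl]ethynyl}cyclohex-2-en-1-one F3.
- LDA/TMSCl converts F3 into the cross-conjugated trimethylsilyl dienol ether F4.
- Saegusa–Ito oxidation (Pd(OAc)2, MeCN) gives the cyclohexa-2,5-dienone F5. It still carries H-4, so it tautomerises at once to 17.

This fallback replaces steps 3 and 6 and costs two more steps.

**Step 3.** The lithium aldolate may revert, mesylation may be incomplete, or γ-deprotonation may compete.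

The fallback avoids any metal aldolate, sets out from 5 and comes back at 9.
- Compound 5 is converted with LDA/TMSCl into its 1-(trimethylsilyloxy)diene F6.
- Aldehyde 2 is converted with HC(OMe)3 and cat. TsOH into 4-(benzyloxy)benzaldehyde dimethyl acetal F7.
- A TMSOTf-catalysed Mukaiyama-type coupling (CH2Cl2, −78 °C) joins F6 and F7 irreversibly through the well-stabilised p-alkoxybenzyl oxocarbenium ion. The product is the β-methoxy ketone F8.
- DBU-induced E1cB loss of methanol from F8 gives 9.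

**Step 7.** The di-ortho-substituted alkyne may stall at the hindered stilbene on the Pd surface, or the catalyst may be poisoned.

The fallback separates the two tasks and uses no surface catalysis. It sets out from 17 and comes back at 18.
- Diimide (TsNHNH2, NaOAc, DME/H2O, reflux) is the smallest concerted H2 donor. It saturates the triple bond to give 2,4-bis[4-(benzyloxy)benzyl]-3-{2-[3-(benzyloxy)-5-methoxyphenyl]ethyl}phenol F9.
- BCl3 with pentamethylbenzene (CH2Cl2, −78 °C) removes the three benzyl ethers by Lewis-acid cleavage with cation scavenging. The aryl methyl ether is left intact, giving 18.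

## Further compounds
F1 | step 6 | 3-(benzyloxy)-2,6-bis[4-(benzyloxy)benzyl]cyclohex-2-en-1-one (racemic) | O=C1C(Cc2ccc(OCc3ccccc3)cc2)CCC(OCc2ccccc2)=C1Cc1ccc(OCc2ccccc2)cc1
F2 | step 6 | 3-(benzyloxy)-2,6-bis[4-(benzyloxy)benzyl]-1-{[3-(benzyloxy)-5-methoxyphenyl]ethynyl}cyclohex-2-en-1-ol (diastereomer mixture) | OC1(C#Cc2cc(OC)cc(OCc3ccccc3)c2)C(Cc2ccc(OCc3ccccc3)cc2)CCC(OCc2ccccc2)=C1Cc1ccc(OCc2ccccc2)cc1
F3 | step 6 | 2,4-bis[4-(benzyloxy)benzyl]-3-{[3-(benzyloxy)-5-methoxyphenyl]ethynyl}cyclohex-2-en-1-one (racemic) | O=C1CCC(Cc2ccc(OCc3ccccc3)cc2)C(C#Cc2cc(OC)cc(OCc3ccccc3)c2)=C1Cc1ccc(OCc2ccccc2)cc1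
F4 | step 6 | trimethylsilyl dienol ether of F3 | C[Si](C)(C)OC1=CCC(Cc2ccc(OCc3ccccc3)cc2)C(C#Cc2cc(OC)cc(OCc3ccccc3)c2)=C1Cc1ccc(OCc2ccccc2)cc1
F5 | step 6 | 2,4-bis[4-(benzyloxy)benzyl]-3-{[3-(benzyloxy)-5-methoxyphenyl]ethynyl}cyclohexa-2,5-dien-1-one | O=C1C=CC(Cc2ccc(OCc3ccccc3)cc2)C(C#Cc2cc(OC)cc(OCc3ccccc3)c2)=C1Cc1ccc(OCc2ccccc2)cc1
F6 | step 3 | 1-(trimethylsilyloxy)diene of 5 | C[Si](C)(C)OC1=CCCC(OCc2ccccc2)=C1Cc1ccc(OCc2ccccc2)cc1
F7 | step 3 | 4-(benzyloxy)benzaldehyde dimethyl acetal | COC(OC)c1ccc(OCc2ccccc2)cc1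
F8 | step 3 | 3-(benzyloxy)-2-[4-(benzyloxy)benzyl]-6-{[4-(benzyloxy)phenyl](methoxy)methyl}cyclohex-2-en-1-one (diastereomer mixture) | O=C1C(C(OC)c2ccc(OCc3ccccc3)cc2)CCC(OCc2ccccc2)=C1Cc1ccc(OCc2ccccc2)cc1
F9 | step 7 | 2,4-bis[4-(benzyloxy)benzyl]-3-{2-[3-(benzyloxy)-5-methoxyphenyl]ethyl}phenol | COc1cc(OCc2ccccc2)cc(CCc2c(Cc3ccc(OCc4ccccc4)cc3)ccc(O)c2Cc2ccc(OCc3ccccc3)cc2)c1
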